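**Retrosynthetic overview**
- The target is the bis-phenol of a diaryl ether. The last disconnection is O-demethylation of the ring A methyl ether (ring A: C1 ether O, C2 OH, C3 Br, C5 Br).
- The strategy rests on ring B (C1' ether O, C2' OH, C3' Br, C5' Br, C6' Br). It is 2,4,6-tribromophenol in which the ether oxygen occupies the former ortho C–Br carbon C1' and the displaced bromine sits on the adjacent carbon C6', meta to the OH, where electrophilic bromination would not put it.
- O–C1' and C6'–Br are therefore disconnected together: anodic ipso C–O coupling of 2,4,6-tribromophenol with 3,5-dibromo-2-methoxyphenol, followed in the same flask by an acid-driven 1,2-bromine shift of the bromodienone.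
- 3,5-Dibromo-2-methoxyphenol comes from 3,5-dibromosalicylaldehyde by O-methylation and Baeyer–Villiger (Dakin-type) oxidation.
- No ring is formed in the route; both benzene rings are bought.

Key step: step 3

Remark: the target has no stereocentre and the tri-ortho-substituted diaryl ether rotates freely, so it is achiral and the requirement of a single enantiomer is met without stereocontrol.

**Step 1**
Reactants: 1 3,5-dibromosalicylaldehyde (3,5-dibromo-2-hydroxybenzaldehyde)
Product: 2 3,5-dibromo-2-methoxybenzaldehyde
Conditions: MeI (1.5 equiv), K2CO3 (2 equiv), DMF, rt to 40 °C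
Reagents that add atoms: iodomethane, CI
Why: Williamson ether synthesis; the acidic phenol is deprotonated by K2CO3 in DMF and the phenoxide is methylated by SN2 on iodomethane, the aldehyde and aryl bromides being inert.

**Step 2**
Reactants: 2 3,5-dibromo-2-methoxybenzaldehyde
Product: 4 3,5-dibromo-2-methoxyphenol, via aryl formate 3 (not isolated)
Conditions: mCPBA (1.5 equiv), CH2Cl2, rt; aqueous wash; then HCl (cat.), MeOH, rt
Reagents that add atoms: meta-chloroperoxybenzoic acid, O=C(OO)c1cccc(Cl)c1
Why: Baeyer–Villiger (Dakin-type) oxidation of an ortho-alkoxybenzaldehyde; in the Criegee adduct the aryl group, activated at the migrating carbon by the ortho methoxy group, should migrate in preference to hydride to give formate 3, which acid-catalysed methanolysis cleaves to the phenol.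

**Step 3**
Reactants: 4 3,5-dibromo-2-methoxyphenol; 5 2,4,6-tribromophenol
Product: 7 3,4,6-tribromo-2-(3,5-dibromo-2-methoxyphenoxy)phenol, via ortho-quinol ether bromodienone 6 (not isolated)
Conditions: divided cell, BDD anode, Pt cathode, constant current (5 mA cm−2, ca. 3 F per mol of 4, until 4 is consumed); 5 (3 equiv), TfOH (0.2 M), Bu4NOTf (0.1 M), HFIP, 0 °C; 4 fed in by syringe pump during the electrolysis
Reagents that add atoms: none
Why: Proposed new method: one-electron oxidation of both phenols at the anode gives phenoxyl radicals, and the unhindered oxygen of the radical from 4 should bond to a bromine-bearing ortho carbon of the 2,4,6-tribromophenoxyl radical (4 may equally trap the two-electron-oxidised phenoxonium ion of 5 through oxygen), giving the racemic dienone 6. O-Protonation of 6 by TfOH in HFIP makes it the ipso arenium ion, in which the bromine on the sp3 carbon can bridge only to the neighbouring CH carbon (the other neighbour is the C–OH carbon); the shift puts the positive charge next to the aryloxy oxygen, and loss of the proton from the carbon that received bromine is irreversible, so O–C1' and C6'–Br are formed. The closest known reactions are the chemical, enzymatic and anodic oxidative couplings of 2,4,6-tribromophenol at its bromine-bearing carbons (which normally end with loss of that bromine), anodic dehydrogenative phenol cross-coupling in HFIP on BDD, and the acid-catalysed 1,2-bromine shift of bromocyclohexadienones to meta-bromophenols. No ring is closed and no stereocentre remains, since the quaternary carbon of 6 is racemic and becomes aromatic again. The step needs cross- over homo-coupling and O-to-C(ortho) bonding, which the excess of 5, the slow feed of 4 (starving its free C4–H and C6–H sites and its self-coupling) and the two ortho carbons of 5 against one para carbon should favour. It also needs migration over loss of bromine, which the strong acid (fast intramolecular shift), the divided cell, the non-nucleophilic triflate electrolyte and the low standing concentration of 4 should favour by removing cathode, bromide and activated arenes as bromine acceptors; the para-coupled dienone would give an isomeric 4-aryloxy-2,3,6-tribromophenol, expected to be separable by chromatography.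

**Step 4**
Reactants: 7 3,4,6-tribromo-2-(3,5-dibromo-2-methoxyphenoxy)phenol
Product: 8 3,4,6-tribromo-2-(3,5-dibromo-2-hydroxyphenoxy)phenol
Conditions: BBr3 (3 equiv), CH2Cl2, −78 °C to rt; then H2O
Reagents that add atoms: none
Why: Lewis-acid cleavage of an aryl methyl ether; BBr3 coordinates the methoxy oxygen and bromide attacks the methyl group by SN2, the diaryl ether and aryl bromides being untouched, and hydrolysis of the aryl borates on work-up frees both phenols.

**Compound list**
1 | 3,5-dibromosalicylaldehyde (3,5-dibromo-2-hydroxybenzaldehyde) | O=Cc1cc(Br)cc(Br)c1O | starting material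
2 | 3,5-dibromo-2-methoxybenzaldehyde | COc1c(Br)cc(Br)cc1C=O | intermediate
3 | 3,5-dibromo-2-methoxyphenyl formate | COc1c(Br)cc(Br)cc1OC=O | intermediate (not isolated)
4 | 3,5-dibromo-2-methoxyphenol | COc1c(O)cc(Br)cc1Br | intermediate
5 | 2,4,6-tribromophenol | Oc1c(Br)cc(Br)cc1Br | starting material
6 | 2,4,6-tribromo-6-(3,5-dibromo-2-methoxyphenoxy)cyclohexa-2,4-dien-1-one (racemic) | COc1c(Br)cc(Br)cc1OC1(Br)C=C(Br)C=C(Br)C1=O | intermediate (not isolated)
7 | 3,4,6-tribromo-2-(3,5-dibromo-2-methoxyphenoxy)phenol | COc1c(Br)cc(Br)cc1Oc1c(O)c(Br)cc(Br)c1Br | intermediate
8 | 3,4,6-tribromo-2-(3,5-dibromo-2-hydroxyphenoxy)phenol | Oc1c(Br)cc(Br)cc1Oc1c(O)c(Br)cc(Br)c1Br | target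

**Step count**
Total steps: 4. Longest linear sequence: 4 steps (1 → 2 → 4 → 7 → 8); 5 is bought and enters at step 3.

**Steps most likely to fail**

1. Step 3 (proposed new method). What may go wrong:
- bonding through the free C4–H or C6–H positions of 4, or at the para carbon of 5, instead of oxygen to ortho carbon;
- expulsion of bromine from the dienone instead of its 1,2-shift;
- homo-coupling, and further oxidation of the product phenol.

Fallback by known chemistry, setting out from 4 and returning at 7:
- SNAr of the potassium phenoxide of 4 (K2CO3, DMF, 80 °C) on commercial 1-bromo-2-fluoro-3-nitrobenzene, at the fluorine ortho to the nitro group, should give 1-bromo-2-(3,5-dibromo-2-methoxyphenoxy)-3-nitrobenzene F1.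
- Reduction with Fe/NH4Cl in aqueous EtOH, which spares aryl bromides, should give 3-bromo-2-(3,5-dibromo-2-methoxyphenoxy)aniline F2.
- NBS (2 equiv, MeCN, 0 °C to rt) should brominate ortho and para to the amino group, giving 3,4,6-tribromo-2-(3,5-dibromo-2-methoxyphenoxy)aniline F3.
- Diazotisation (NaNO2, H2SO4/AcOH, 0 °C) and hydroxydediazoniation (Cu2O, Cu(NO3)2, H2O) should convert F3 into 7.

2. Step 2. What may go wrong: hydride migration in the Criegee adduct, favoured because two bromines lower the migratory aptitude of the aryl group, which would lead to the benzoic acid.

Fallback, setting out from 2 and returning at 4 (hydrogen is replaced by methyl, a poor migrating group):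
- MeMgBr (THF, −78 to 0 °C) should give racemic 1-(3,5-dibromo-2-methoxyphenyl)ethanol F4.
- Dess–Martin oxidation should give 1-(3,5-dibromo-2-methoxyphenyl)ethanone F5.
- Baeyer–Villiger oxidation with trifluoroperacetic acid (buffered, CH2Cl2) should give 3,5-dibromo-2-methoxyphenyl acetate F6.
- K2CO3/MeOH should cleave F6 to 4.

3. Step 4. What may go wrong: slow cleavage of the methyl ether flanked by bromine and the aryloxy group, together with loss or migration of ortho/para bromine on the phenol rings promoted by the HBr and Lewis acid present.

Fallback, setting out from 7 and returning at 8: nucleophilic demethylation under basic, acid-free conditions with sodium ethanethiolate in DMF at about 100 °C. The thiolate attacks the methyl group by SN2 and releases the stabilised phenoxide, while ring B is protected from substitution as its phenoxide. No new compound is made on the way.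

**Further compounds**
F1 | step 3 | 1-bromo-2-(3,5-dibromo-2-methoxyphenoxy)-3-nitrobenzene | COc1c(Br)cc(Br)cc1Oc1c(Br)cccc1[N+](=O)[O-]
F2 | step 3 | 3-bromo-2-(3,5-dibromo-2-methoxyphenoxy)aniline | COc1c(Br)cc(Br)cc1Oc1c(N)cccc1Br
F3 | step 3 | 3,4,6-tribromo-2-(3,5-dibromo-2-methoxyphenoxy)aniline | COc1c(Br)cc(Br)cc1Oc1c(N)c(Br)cc(Br)c1Br
F4 | step 2 | 1-(3,5-dibromo-2-methoxyphenyl)ethanol (racemic) | COc1c(Br)cc(Br)cc1C(C)O
F5 | step 2 | 1-(3,5-dibromo-2-methoxyphenyl)ethanone | COc1c(Br)cc(Br)cc1C(C)=O
F6 | step 2 | 3,5-dibromo-2-methoxyphenyl acetate | COc1c(Br)cc(Br)cc1OC(C)=O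
F0 | step 4 | none | none
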